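**Plan**

- Numbering used: ring carbons C1–C10 (C3 carries the isobutyrate, C4=C5 and C6–O belong to the butenolide, C7/C8 are the lactone fusion, C9=C10 is the ring alkene), C11–C13 the methylene lactone, C14 the CH2OH carbon, C15 the butenolide carbonyl.
- Retrosynthesis: late cuts are the PMB ether, C11=C13, the isobutyrate and the C3 carbinol (back to a ketone). The butenolide is then read as the hydrolysis product of a 2-methoxyfuran, and this furan is cut at C5–C6 and C4–C15 in one stroke to the open-chain oxazole–ynone 21. Compound 21 is cut at the oxazole (C6 carboxyl plus alanine ester), at C7–C8 (aldol) and at C10–C1 (Suzuki).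
- Enabling feature: the butenolide atoms C6–O–C15(=O) with C4=C5 are a masked 2-oxyfuran. C6–O–C15 maps onto C2–O1–C5 of a 5-methoxyoxazole grown from the C6 carboxyl of a paraconic acid, C4=C5 maps onto a terminal ynone (C3 at ketone level as activator), and the N=C(CH3) unit of the oxazole leaves as acetonitrile.
- Forward order: chain (C10–C1), γ-lactone (C7–C8 aldol, lactonization), oxazole, then the ten-membered carbocycle and the furan together (step 14), C3 carbinol and ester, methylene, butenolide, deprotection.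
- Stereochemistry: C9=C10 from a (Z)-enol triflate coupled with retention; C7 and C8 from the (S)-benzyloxazolidinone syn-aldol; C3 from oxazaborolidine-controlled reduction; C6 from protonation of the ansa furan on its unbridged face.

Key step: step 14

Remark on the chemistry: racemic pent-1-en-4-yn-3-ol is used. Its carbinol carbon (C3) is carried in both configurations and is erased at ynone 21, so 6–10 are racemic, 14–20 are C3-epimer pairs, and their SMILES leave C3 open.

Step 1
Reactants: 1 ethyl 4-chloro-3-oxobutanoate; 2 4-methoxybenzyl alcohol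
Product: 3 ethyl 4-[(4-methoxybenzyl)oxy]-3-oxobutanoate
Conditions: NaH (2.2 equiv), THF, 0 °C → rt; aq. HCl
Reagents that add atoms: none
Why: Williamson-type displacement of the γ-chloride by the alkoxide on the enolized β-keto ester installs the protected C14 oxygen, the second equivalent of base keeping the β-keto ester as its enolate.

Step 2
Reactants: 3 ethyl 4-[(4-methoxybenzyl)oxy]-3-oxobutanoate
Product: 4 ethyl (2Z)-4-[(4-methoxybenzyl)oxy]-3-{[(trifluoromethyl)sulfonyl]oxy}but-2-enoate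
Conditions: Tf2O, aq. LiOH, PhMe, 5 °C
Reagents that add atoms: trifluoromethanesulfonic anhydride, O=S(=O)(OS(=O)(=O)C(F)(F)F)C(F)(F)F
Why: O-triflation of the lithium-chelated (Z)-enolate of the β-keto ester (stereoselective enol triflate formation) puts the triflate cis to the ester and so fixes the later C9=C10 geometry.

Step 3
Reactants: 5 pent-1-en-4-yn-3-ol (racemic)
Product: 6 triethyl{[5-(triethylsilyl)pent-1-en-4-yn-3-yl]oxy}silane
Conditions: n-BuLi (2.1 equiv), THF, −78 °C; Et3SiCl (2.2 equiv), −78 °C → rt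
Reagents that add atoms: chlorotriethylsilane, CC[Si](CC)(CC)Cl
Why: Double deprotonation (O–H and alkyne C–H) and silylation cap both positions in one operation, so that the alkyne is inert in steps 4–11.

Step 4
Reactants: 6 triethyl{[5-(triethylsilyl)pent-1-en-4-yn-3-yl]oxy}silane; 4 ethyl (2Z)-4-[(4-methoxybenzyl)oxy]-3-{[(trifluoromethyl)sulfonyl]oxy}but-2-enoate
Product: 8 ethyl (2E)-3-{[(4-methoxybenzyl)oxy]methyl}-6-[(triethylsilyl)oxy]-8-(triethylsilyl)oct-2-en-7-ynoate, via B-alkyl-9-BBN adduct 7 (not isolated)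
Conditions: 9-BBN, THF, 0 °C → rt; then 4, PdCl2(dppf) (cat.), AsPh3, Cs2CO3, DMF/H2O, rt
Reagents that add atoms: none
Why: Anti-Markovnikov hydroboration of the terminal alkene and B-alkyl Suzuki–Miyaura coupling with the activated enol triflate form C10–C1 with retention, which places the chain cis to the ester (C8 cis to C1 as in the target).

Step 5
Reactants: 8 ethyl (2E)-3-{[(4-methoxybenzyl)oxy]methyl}-6-[(triethylsilyl)oxy]-8-(triethylsilyl)oct-2-en-7-ynoate
Product: 9 (2E)-3-{[(4-methoxybenzyl)oxy]methyl}-6-[(triethylsilyl)oxy]-8-(triethylsilyl)oct-2-en-7-yn-1-ol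
Conditions: DIBAL-H (2.2 equiv), CH2Cl2, −78 °C; Rochelle salt
Reagents that add atoms: none
Why: 1,2-Reduction of the conjugated ester by DIBAL-H gives the allylic alcohol without touching the silyl groups or the alkene geometry.

Step 6
Reactants: 9 (2E)-3-{[(4-methoxybenzyl)oxy]methyl}-6-[(triethylsilyl)oxy]-8-(triethylsilyl)oct-2-en-7-yn-1-ol
Product: 10 (2E)-3-{[(4-methoxybenzyl)oxy]methyl}-6-[(triethylsilyl)oxy]-8-(triethylsilyl)oct-2-en-7-ynal
Conditions: MnO2, CH2Cl2, rt
Reagents that add atoms: none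
Why: Neutral allylic oxidation with MnO2 gives the enal (C8) without E/Z isomerization.

Step 7
Reactants: 11 (4S)-4-benzyl-1,3-oxazolidin-2-one; 12 methyl 4-chloro-4-oxobutanoate
Product: 13 methyl 4-[(4S)-4-benzyl-2-oxo-1,3-oxazolidin-3-yl]-4-oxobutanoate
Conditions: n-BuLi, THF, −78 °C; then 12, −78 → 0 °C
Reagents that add atoms: none
Why: N-Acylation of the lithiated oxazolidinone by the acid chloride gives the succinate imide that carries C6, C7, C11 and C12.

Step 8
Reactants: 13 methyl 4-[(4S)-4-benzyl-2-oxo-1,3-oxazolidin-3-yl]-4-oxobutanoate; 10 (2E)-3-{[(4-methoxybenzyl)oxy]methyl}-6-[(triethylsilyl)oxy]-8-(triethylsilyl)oct-2-en-7-ynal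
Product: 15 (4S)-4-benzyl-3-({(2R,3S)-2-[(1E)-2-{[(4-methoxybenzyl)oxy]methyl}-5-[(triethylsilyl)oxy]-7-(triethylsilyl)hept-1-en-6-yn-1-yl]-5-oxotetrahydrofuran-3-yl}carbonyl)-1,3-oxazolidin-2-one, via syn-aldol adduct 14 (not isolated)
Conditions: Bu2BOTf, iPr2NEt, CH2Cl2, 0 °C; 10, −78 → 0 °C; pH 7 buffer, MeOH, H2O2; then PPTS (cat.), PhMe, 50 °C
Reagents that add atoms: none
Why: Evans syn-aldol through the (Z)-boron enolate and a Zimmerman–Traxler transition state, in which the benzyl group of the auxiliary sets C7 and C8, followed by lactonization of the γ-hydroxy ester, which turns the syn adduct into the trans-lactone.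

Step 9
Reactants: 15 (4S)-4-benzyl-3-({(2R,3S)-2-[(1E)-2-{[(4-methoxybenzyl)oxy]methyl}-5-[(triethylsilyl)oxy]-7-(triethylsilyl)hept-1-en-6-yn-1-yl]-5-oxotetrahydrofuran-3-yl}carbonyl)-1,3-oxazolidin-2-one
Product: 16 (2R,3S)-2-[(1E)-2-{[(4-methoxybenzyl)oxy]methyl}-5-[(triethylsilyl)oxy]-7-(triethylsilyl)hept-1-en-6-yn-1-yl]-5-oxotetrahydrofuran-3-carboxylic acid
Conditions: LiOH, H2O2, THF/H2O, 0 °C; Na2SO3; 1 M HCl to pH 3
Reagents that add atoms: hydrogen peroxide (acting as lithium hydroperoxide), OO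
Why: Hydroperoxide attacks the exocyclic imide carbonyl selectively (standard auxiliary cleavage), and any opened lactone recloses on acidification to the thermodynamically preferred trans-paraconic acid.

Step 10
Reactants: 16 (2R,3S)-2-[(1E)-2-{[(4-methoxybenzyl)oxy]methyl}-5-[(triethylsilyl)oxy]-7-(triethylsilyl)hept-1-en-6-yn-1-yl]-5-oxotetrahydrofuran-3-carboxylic acid; 17 methyl L-alaninate hydrochloride
Product: 18 methyl N-({(2R,3S)-2-[(1E)-2-{[(4-methoxybenzyl)oxy]methyl}-5-[(triethylsilyl)oxy]-7-(triethylsilyl)hept-1-en-6-yn-1-yl]-5-oxotetrahydrofuran-3-yl}carbonyl)-L-alaninate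
Conditions: EDC·HCl, HOBt, iPr2NEt, CH2Cl2, 0 °C → rt
Reagents that add atoms: none
Why: Carbodiimide amide coupling attaches the amino ester whose carboxyl carbon will become C15 and whose N–C(CH3) unit will later be expelled.

Step 11
Reactants: 18 methyl N-({(2R,3S)-2-[(1E)-2-{[(4-methoxybenzyl)oxy]methyl}-5-[(triethylsilyl)oxy]-7-(triethylsilyl)hept-1-en-6-yn-1-yl]-5-oxotetrahydrofuran-3-yl}carbonyl)-L-alaninate
Product: 19 (4S,5R)-4-(5-methoxy-4-methyl-1,3-oxazol-2-yl)-5-[(1E)-2-{[(4-methoxybenzyl)oxy]methyl}-5-[(triethylsilyl)oxy]-7-(triethylsilyl)hept-1-en-6-yn-1-yl]dihydrofuran-2(3H)-one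
Conditions: PPh3, I2, Et3N, CH2Cl2, 0 °C → rt
Reagents that add atoms: none
Why: Robinson–Gabriel-type cyclodehydration of the α-acylamino ester with the phosphonium dehydrating system gives the 5-methoxyoxazole, the alanine stereocenter becoming sp2.

Step 12
Reactants: 19 (4S,5R)-4-(5-methoxy-4-methyl-1,3-oxazol-2-yl)-5-[(1E)-2-{[(4-methoxybenzyl)oxy]methyl}-5-[(triethylsilyl)oxy]-7-(triethylsilyl)hept-1-en-6-yn-1-yl]dihydrofuran-2(3H)-one
Product: 20 (4S,5R)-5-[(1E)-5-hydroxy-2-{[(4-methoxybenzyl)oxy]methyl}hept-1-en-6-yn-1-yl]-4-(5-methoxy-4-methyl-1,3-oxazol-2-yl)dihydrofuran-2(3H)-one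
Conditions: TBAF, THF, 0 °C; aq. NH4Cl
Reagents that add atoms: none
Why: Fluoride cleaves both the O–Si and the C(sp)–Si bond under non-acidic conditions that the acid-labile alkoxyoxazole tolerates.

Step 13
Reactants: 20 (4S,5R)-5-[(1E)-5-hydroxy-2-{[(4-methoxybenzyl)oxy]methyl}hept-1-en-6-yn-1-yl]-4-(5-methoxy-4-methyl-1,3-oxazol-2-yl)dihydrofuran-2(3H)-one
Product: 21 (4S,5R)-4-(5-methoxy-4-methyl-1,3-oxazol-2-yl)-5-[(1E)-2-{[(4-methoxybenzyl)oxy]methyl}-5-oxohept-1-en-6-yn-1-yl]dihydrofuran-2(3H)-one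
Conditions: Dess–Martin periodinane, pyridine, CH2Cl2, 0 °C; used at once
Reagents that add atoms: none
Why: Dess–Martin oxidation of the propargylic alcohol gives the terminal ynone, which raises C3 to the oxidation level that activates the alkyne and erases the C3 epimer mixture.

Step 14
Reactants: 21 (4S,5R)-4-(5-methoxy-4-methyl-1,3-oxazol-2-yl)-5-[(1E)-2-{[(4-methoxybenzyl)oxy]methyl}-5-oxohept-1-en-6-yn-1-yl]dihydrofuran-2(3H)-one
Product: 23 ansa-furan ketone (2-methoxyfuran bridged from C6 to C4 by the C7–C8–C9=C10–C1–C2–C3(=O) chain; trans-lactone 7S/8R intact), via oxa-aza-norbornadiene cycloadduct 22 (not isolated)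
Conditions: PhMe (1 mM), BHT (cat.), 110 °C
Reagents that add atoms: none
Why: Proposed new method: the 2-aza-diene of the 5-methoxyoxazole (termini C6 and C15) adds the ynone C4≡C5 in a [4+2] cycloaddition to the 7-oxa-2-azanorbornadiene 22, which loses acetonitrile by retro-[4+2] and leaves the 2-methoxy-3-acylfuran, so that C5–C6 and C4–C15 form in one thermal operation; the closest known reaction type is the oxazole–alkynone Diels–Alder/cycloreversion furan synthesis (Kondrat'eva type, known between two molecules and in ring-fused intramolecular form), run here in a macrocyclizing, bridging sense that has no direct precedent. The five-membered ring closes as a formal [3+2] (C6–O–C15 onto C4≡C5 with extrusion of the N=C(CH3) unit), and the ten-membered carbocycle closes through C5–C6 as an ansa (meta-bridged) ring, because the tether joins the diene terminus C6 to the alkyne carbon C4 that bonds to the far terminus C15. No lasting stereocenter is created (the bridgeheads of 22 become sp2), but the trans-lactone at C7/C8 decides over which furan face the seven-carbon bridge lies, and step 18 reads this planar chirality out at C6. The step needs regioselectivity, which is secured electronically because the largest LUMO coefficient of the ynone (terminal C5) meets the largest HOMO coefficient of the alkoxyoxazole (C6, the terminus remote from OMe), so that the only competing intramolecular mode (ring-fused, nine-membered, C4–C6/C5–C15) is the electronically mismatched one; it needs ring closure to outrun intermolecular cycloaddition, which is secured by 1 mM dilution and by the turn elements of the substrate (cis C9=C10, trans-lactone); and it needs chemoselectivity, which is secured because the ynone is the only activated π-bond (the methylene lactone is installed later). The driving force is the formation of an aromatic furan and a nitrile, which pays for the strain of the [7](2,4)furanophane, a ring type known from ansa-bridged pyrrole natural products.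

Step 15
Reactants: 23 ansa-furan ketone
Product: 24 (3S)-ansa-furan carbinol (C3–OH; otherwise as 23)
Conditions: (R)-2-methyl-CBS-oxazaborolidine, BH3·SMe2, THF, −20 °C → rt; MeOH; Et3N-washed silica
Reagents that add atoms: none
Why: Corey–Bakshi–Shibata reduction with the furyl group as the large and the CH2 chain as the small substituent delivers hydride to the face that gives the (3S)-carbinol (reagent control by the (R)-oxazaborolidine).

Step 16
Reactants: 24 (3S)-ansa-furan carbinol
Product: 25 (3S)-ansa-furan isobutyrate (C3–OC(=O)CH(CH3)2)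
Conditions: (iPrCO)2O, Et3N, DMAP (cat.), CH2Cl2, 0 °C
Reagents that add atoms: isobutyric anhydride, CC(C)C(=O)OC(=O)C(C)C
Why: DMAP-catalyzed acylation caps the acid-sensitive furyl carbinol under basic conditions with retention at C3.

Step 17
Reactants: 25 (3S)-ansa-furan isobutyrate
Product: 28 α-methylene lactone ansa-furan (C11=C13 installed; otherwise as 25), via Mannich base 26 (not isolated), via trimethylammonium iodide 27 (not isolated)
Conditions: LDA, THF, −78 °C; CH2=NMe2+ I−, −78 → 0 °C; MeI, CH2Cl2, rt; aq. NaHCO3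
Reagents that add atoms: N,N-dimethylmethyleneiminium iodide (Eschenmoser's salt), C=[N+](C)C.[I-]
Why: The kinetic lithium enolate of the γ-lactone (the only unhindered acidic CH2; the isobutyrate methine is hindered and the methoxyfuran is base-stable) undergoes a Mannich reaction, and quaternization followed by β-elimination gives the exocyclic methylene, the transient C11 stereocenter being lost.

Step 18
Reactants: 28 α-methylene lactone ansa-furan
Product: 29 O14-(4-methoxybenzyl) ether of the target (3S,6R,7S,8R)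
Conditions: AcOH/THF/H2O, 0 °C → rt
Reagents that add atoms: water, O
Why: The 2-methoxyfuran is a cyclic ketene acetal that hydrolyzes under weak acid (C-protonation at C6, water addition at C15, loss of methanol) to the conjugated butenolide, the C6 stereocenter being set by protonation on the furan face not covered by the ansa bridge, a face fixed by the C7/C8 trans-lactone and expected to give 6R, while the weak acid keeps C-protonation ahead of ionization of the C3 ester.

Step 19
Reactants: 29 O14-(4-methoxybenzyl) ether of the target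
Product: 30 target CNP0322767.4
Conditions: DDQ, CH2Cl2/pH 7 buffer, 0 °C
Reagents that add atoms: none
Why: Oxidative cleavage of the 4-methoxybenzyl ether by DDQ frees the C14 alcohol without affecting the esters, the butenolide or the methylene lactone.

**Compound list**

1 | ethyl 4-chloro-3-oxobutanoate | CCOC(=O)CC(=O)CCl | starting material
2 | 4-methoxybenzyl alcohol | COc1ccc(CO)cc1 | starting material
3 | ethyl 4-[(4-methoxybenzyl)oxy]-3-oxobutanoate | CCOC(=O)CC(=O)COCc1ccc(OC)cc1 | intermediate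
4 | ethyl (2Z)-4-[(4-methoxybenzyl)oxy]-3-{[(trifluoromethyl)sulfonyl]oxy}but-2-enoate | CCOC(=O)/C=C(\OS(=O)(=O)C(F)(F)F)COCc1ccc(OC)cc1 | intermediate
5 | pent-1-en-4-yn-3-ol (racemic) | C=CC(O)C#C | starting material
6 | triethyl{[5-(triethylsilyl)pent-1-en-4-yn-3-yl]oxy}silane (racemic) | C=CC(O[Si](CC)(CC)CC)C#C[Si](CC)(CC)CC | intermediate
7 | 9-{3-[(triethylsilyl)oxy]-5-(triethylsilyl)pent-4-yn-1-yl}-9-borabicyclo[3.3.1]nonane (not isolated) | CC[Si](CC)(CC)OC(CCB1C2CCCC1CCC2)C#C[Si](CC)(CC)CC | intermediate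
8 | ethyl (2E)-3-{[(4-methoxybenzyl)oxy]methyl}-6-[(triethylsilyl)oxy]-8-(triethylsilyl)oct-2-en-7-ynoate | CCOC(=O)/C=C(/COCc1ccc(OC)cc1)CCC(O[Si](CC)(CC)CC)C#C[Si](CC)(CC)CC | intermediate
9 | (2E)-3-{[(4-methoxybenzyl)oxy]methyl}-6-[(triethylsilyl)oxy]-8-(triethylsilyl)oct-2-en-7-yn-1-ol | OC/C=C(/COCc1ccc(OC)cc1)CCC(O[Si](CC)(CC)CC)C#C[Si](CC)(CC)CC | intermediate
10 | (2E)-3-{[(4-methoxybenzyl)oxy]methyl}-6-[(triethylsilyl)oxy]-8-(triethylsilyl)oct-2-en-7-ynal | O=C/C=C(/COCc1ccc(OC)cc1)CCC(O[Si](CC)(CC)CC)C#C[Si](CC)(CC)CC | intermediate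
11 | (4S)-4-benzyl-1,3-oxazolidin-2-one | O=C1OC[C@H](Cc2ccccc2)N1 | starting material
12 | methyl 4-chloro-4-oxobutanoate | COC(=O)CCC(=O)Cl | starting material
13 | methyl 4-[(4S)-4-benzyl-2-oxo-1,3-oxazolidin-3-yl]-4-oxobutanoate | COC(=O)CCC(=O)N1[C@@H](Cc2ccccc2)COC1=O | intermediate
14 | methyl (3S,4R,5E)-3-{[(4S)-4-benzyl-2-oxo-1,3-oxazolidin-3-yl]carbonyl}-4-hydroxy-6-{[(4-methoxybenzyl)oxy]methyl}-9-[(triethylsilyl)oxy]-11-(triethylsilyl)undec-5-en-10-ynoate (syn-aldol adduct, not isolated) | COC(=O)C[C@H](C(=O)N1[C@@H](Cc2ccccc2)COC1=O)[C@H](O)/C=C(/COCc1ccc(OC)cc1)CCC(O[Si](CC)(CC)CC)C#C[Si](CC)(CC)CC | intermediate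
15 | (4S)-4-benzyl-3-({(2R,3S)-2-[(1E)-2-{[(4-methoxybenzyl)oxy]methyl}-5-[(triethylsilyl)oxy]-7-(triethylsilyl)hept-1-en-6-yn-1-yl]-5-oxotetrahydrofuran-3-yl}carbonyl)-1,3-oxazolidin-2-one | O=C1C[C@H](C(=O)N2[C@@H](Cc3ccccc3)COC2=O)[C@@H](/C=C(/COCc2ccc(OC)cc2)CCC(O[Si](CC)(CC)CC)C#C[Si](CC)(CC)CC)O1 | intermediate
16 | (2R,3S)-2-[(1E)-2-{[(4-methoxybenzyl)oxy]methyl}-5-[(triethylsilyl)oxy]-7-(triethylsilyl)hept-1-en-6-yn-1-yl]-5-oxotetrahydrofuran-3-carboxylic acid | O=C1C[C@H](C(=O)O)[C@@H](/C=C(/COCc2ccc(OC)cc2)CCC(O[Si](CC)(CC)CC)C#C[Si](CC)(CC)CC)O1 | intermediate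
17 | methyl L-alaninate hydrochloride | C[C@H](N)C(=O)OC.Cl | starting material
18 | methyl N-({(2R,3S)-2-[(1E)-2-{[(4-methoxybenzyl)oxy]methyl}-5-[(triethylsilyl)oxy]-7-(triethylsilyl)hept-1-en-6-yn-1-yl]-5-oxotetrahydrofuran-3-yl}carbonyl)-L-alaninate | O=C1C[C@H](C(=O)N[C@@H](C)C(=O)OC)[C@@H](/C=C(/COCc2ccc(OC)cc2)CCC(O[Si](CC)(CC)CC)C#C[Si](CC)(CC)CC)O1 | intermediate
19 | (4S,5R)-4-(5-methoxy-4-methyl-1,3-oxazol-2-yl)-5-[(1E)-2-{[(4-methoxybenzyl)oxy]methyl}-5-[(triethylsilyl)oxy]-7-(triethylsilyl)hept-1-en-6-yn-1-yl]dihydrofuran-2(3H)-one | O=C1C[C@H](c2nc(C)c(OC)o2)[C@@H](/C=C(/COCc2ccc(OC)cc2)CCC(O[Si](CC)(CC)CC)C#C[Si](CC)(CC)CC)O1 | intermediate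
20 | (4S,5R)-5-[(1E)-5-hydroxy-2-{[(4-methoxybenzyl)oxy]methyl}hept-1-en-6-yn-1-yl]-4-(5-methoxy-4-methyl-1,3-oxazol-2-yl)dihydrofuran-2(3H)-one | O=C1C[C@H](c2nc(C)c(OC)o2)[C@@H](/C=C(/COCc2ccc(OC)cc2)CCC(O)C#C)O1 | intermediate
21 | (4S,5R)-4-(5-methoxy-4-methyl-1,3-oxazol-2-yl)-5-[(1E)-2-{[(4-methoxybenzyl)oxy]methyl}-5-oxohept-1-en-6-yn-1-yl]dihydrofuran-2(3H)-one | O=C1C[C@H](c2nc(C)c(OC)o2)[C@@H](/C=C(/COCc2ccc(OC)cc2)CCC(=O)C#C)O1 | intermediate
22 | bridged cycloadduct: 7-oxa-2-azabicyclo[2.2.1]hepta-2,5-diene with bridgeheads C6 and C15(OMe), C4=C5 and N=C(CH3) bridges, spanned from C6 to C4 by the keto chain (not isolated; bridgeheads drawn for the diastereomer that leads to 6R) | CO[C@]12O[C@]3(N=C1C)C=C2C(=O)CC/C(COCc1ccc(OC)cc1)=C\[C@H]1OC(=O)C[C@@H]13 | intermediate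
23 | ansa-furan ketone: 2-methoxyfuran (C15–OMe) bridged from C6 to C4 by C7–C8–C9=C10–C1–C2–C3(=O); trans-γ-lactone on C7/C8 (7S,8R); C10 bears CH2O-PMB | COc1oc2cc1C(=O)CC/C(COCc1ccc(OC)cc1)=C\[C@H]1OC(=O)C[C@@H]12 | intermediate
24 | (3S)-ansa-furan carbinol (C3–OH; otherwise as 23) | COc1oc2cc1[C@@H](O)CC/C(COCc1ccc(OC)cc1)=C\[C@H]1OC(=O)C[C@@H]12 | intermediate
25 | (3S)-ansa-furan isobutyrate (C3–O-isobutyryl; otherwise as 23) | COc1oc2cc1[C@@H](OC(=O)C(C)C)CC/C(COCc1ccc(OC)cc1)=C\[C@H]1OC(=O)C[C@@H]12 | intermediate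
26 | Mannich base: 25 carrying CH2NMe2 on C11 (both C11 configurations, not isolated) | COc1oc2cc1[C@@H](OC(=O)C(C)C)CC/C(COCc1ccc(OC)cc1)=C\[C@H]1OC(=O)C(CN(C)C)[C@@H]12 | intermediate
27 | trimethylammonium iodide of 26 (not isolated) | COc1oc2cc1[C@@H](OC(=O)C(C)C)CC/C(COCc1ccc(OC)cc1)=C\[C@H]1OC(=O)C(C[N+](C)(C)C)[C@@H]12.[I-] | intermediate
28 | α-methylene lactone ansa-furan (C11=C13; otherwise as 25) | COc1oc2cc1[C@@H](OC(=O)C(C)C)CC/C(COCc1ccc(OC)cc1)=C\[C@H]1OC(=O)C(=C)[C@@H]12 | intermediate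
29 | O14-(4-methoxybenzyl) ether of the target (3S,6R,7S,8R) | C=C1C(=O)O[C@@H]2/C=C(/COCc3ccc(OC)cc3)CC[C@H](OC(=O)C(C)C)C3=C[C@@H](OC3=O)[C@@H]12 | intermediate
30 | CNP0322767.4: ten-membered carbocycle with C3 isobutyrate (3S), C4/C6-bridging butenolide (6R), trans-fused α-methylene-γ-lactone on C7/C8 (7S,8R), C9=C10 with C8 cis to C1, CH2OH on C10 | C=C1C(=O)O[C@@H]2/C=C(/CO)CC[C@H](OC(=O)C(C)C)C3=C[C@@H](OC3=O)[C@@H]12 | target

**Totals and risks**

Total step count: 19. Longest linear sequence: 17 steps (1, 2, 4–6, 8–19).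

Steps most likely to fail:

1. Step 14 (Proposed new method). What may go wrong: intermolecular cycloaddition (oligomers) outruns ring closure, or the strain of the ansa bridge stops the closure. Fallback with known reactions, setting out from acid 16 and returning at 23: the two bonds are made one after the other. Acid 16 is reduced through its mixed anhydride (isobutyl chloroformate, N-methylmorpholine; NaBH4) to the hydroxymethyl lactone F1 and oxidized (Dess–Martin) to the lactone aldehyde F2. AgF and N-iodosuccinimide exchange the alkynyl silyl group for iodine to give the iodoalkyne aldehyde F3. An intramolecular Nozaki–Hiyama–Kishi reaction (CrCl2, NiCl2 cat., THF, high dilution) closes the ten-membered ring at C5–C6 to the cyclic propargylic alcohol F4. Palladium-catalyzed cyclocarbonylation of the alkynol (Pd(dba)2, 1,4-bis(diphenylphosphino)butane, CO/H2) attaches C15 to C4 and closes the silyloxy butenolide F5. TBAF/AcOH frees the hydroxy butenolide F6, Dess–Martin oxidation gives the 3-acylbutenolide F7, and O-methylation of its 2-hydroxyfuran tautomer (Me3SiCHN2, MeOH/PhMe) gives 23. The C3 and C6 configurations of F1–F6 are irrelevant because both are erased at F7.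

2. Step 18. What may go wrong: protonation from the wrong furan face (C6 epimer), or ionization of the C3 ester before C-protonation. Fallback setting out from 28 and returning at 29: C6 is set by hydride addition to a ketone instead of by protonation. Dye-sensitized photo-oxygenation of the methoxyfuran (O2, rose bengal, hν, CH2Cl2/MeOH, −78 °C; Me2S) opens it to the (Z)-γ-keto enoate F8. Luche reduction (NaBH4, CeCl3·7H2O, MeOH, −78 °C) of the C6 ketone, followed by spontaneous lactonization of the cis hydroxy ester, gives 29.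

3. Step 15. What may go wrong: poor or reversed facial selectivity because the ansa bridge overrides the reagent, and slow reduction of the electron-rich furyl ketone. Fallback setting out from 23 and returning at 25: the reduction is run under substrate control (NaBH4, CeCl3·7H2O, MeOH) to the (3R)-carbinol F9, which is esterified with inversion under Mitsunobu conditions (isobutyric acid, PPh3, diisopropyl azodicarboxylate) to give 25 directly.

Further compounds

F1 | step 14 | (4R,5R)-4-(hydroxymethyl)-5-[(1E)-2-{[(4-methoxybenzyl)oxy]methyl}-5-[(triethylsilyl)oxy]-7-(triethylsilyl)hept-1-en-6-yn-1-yl]dihydrofuran-2(3H)-one | O=C1C[C@H](CO)[C@@H](/C=C(/COCc2ccc(OC)cc2)CCC(O[Si](CC)(CC)CC)C#C[Si](CC)(CC)CC)O1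
F2 | step 14 | (2R,3S)-2-[(1E)-2-{[(4-methoxybenzyl)oxy]methyl}-5-[(triethylsilyl)oxy]-7-(triethylsilyl)hept-1-en-6-yn-1-yl]-5-oxotetrahydrofuran-3-carbaldehyde | O=C1C[C@H](C=O)[C@@H](/C=C(/COCc2ccc(OC)cc2)CCC(O[Si](CC)(CC)CC)C#C[Si](CC)(CC)CC)O1
F3 | step 14 | (2R,3S)-2-[(1E)-7-iodo-2-{[(4-methoxybenzyl)oxy]methyl}-5-[(triethylsilyl)oxy]hept-1-en-6-yn-1-yl]-5-oxotetrahydrofuran-3-carbaldehyde | O=C1C[C@H](C=O)[C@@H](/C=C(/COCc2ccc(OC)cc2)CCC(O[Si](CC)(CC)CC)C#CI)O1
F4 | step 14 | cyclic propargylic alcohol: ten-membered ring closed at C5–C6, C4≡C5, 6-OH, 3-OSiEt3, trans-lactone on C7/C8 as in 16 (C3 and C6 in both configurations) | O=C1C[C@@H]2C(O)C#CC(O[Si](CC)(CC)CC)CC/C(COCc3ccc(OC)cc3)=C\[C@H]2O1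
F5 | step 14 | silyloxy butenolide: C4/C6-bridging butenolide, 3-OSiEt3, lactone without C13, O14-PMB (C3 and C6 in both configurations) | O=C1C[C@@H]2C3C=C(C(=O)O3)C(O[Si](CC)(CC)CC)CC/C(COCc3ccc(OC)cc3)=C\[C@H]2O1
F6 | step 14 | hydroxy butenolide: as F5 with free 3-OH | O=C1C[C@@H]2C3C=C(C(=O)O3)C(O)CC/C(COCc3ccc(OC)cc3)=C\[C@H]2O1
F7 | step 14 | 3-acylbutenolide: as F6 with C3 ketone (C6 labile) | O=C1C[C@@H]2C3C=C(C(=O)O3)C(=O)CC/C(COCc3ccc(OC)cc3)=C\[C@H]2O1
F8 | step 18 | (Z)-γ-keto enoate: ten-membered ring with C6 ketone, C4=C5 carrying the C15 methyl ester cis to C6, 3-isobutyrate, methylene lactone, O14-PMB | COC(=O)/C1=C\C(=O)[C@H]2C(=C)C(=O)O[C@@H]2/C=C(/COCc2ccc(OC)cc2)CC[C@@H]1OC(=O)C(C)C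
F9 | step 15 | (3R)-ansa-furan carbinol (C3 epimer of 24) | COc1oc2cc1[C@H](O)CC/C(COCc1ccc(OC)cc1)=C\[C@H]1OC(=O)C[C@@H]12
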